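A leftover stood in the charges: each complex with three exchanged takes 3 incoming ligand, and this flask holds 2.00 per starting complex. So incoming ligand is the limiting reagent, and I defined the ligand ceiling as charged c(incoming ligand) over 3 times charged c(starting complex): 66.7 %. At least 33.3 % of the starting complex charged to this flask must therefore stay short of three exchanged.

common to all: starting complex 0.050 M (fed, over 4.0 min)
- blue: incoming ligand 0.10 M; the very flask that is asked about, followed so far; the fed solution adds 1.0 times the starting volume
- flask: incoming ligand 0.100 M; the fed solution adds 1.0 times the starting volume; time 5.0 h

The feed adds volume, but both charges count on the starting volume, so the ceiling stays put.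

blue run (percent of the starting complex charged)

| time / min | complex with three exchanged / % |
|---|---|
| 2.00 | 10.3 |
| 4.00 | 19.5 |
| 8.00 | 22.7 |
| 15.0 | 22.4 |
| 30.0 | 21.0 |
| 60.0 | 17.9 |
| 120 | 16.4 |

(standard deviation of a reading: 0.5 percentage points)

- every charge counts on the volume at the start, and the solution that is fed holds the whole dose
- percentages count the whole charge, also what has not yet gone in

The blue run is this very flask, so its readings are the flask's own. They climb to 22.7 % at 8.00 min, and the next reading differs by 0.3 percentage points, with a scatter of 0.5 points. Each exchange uses one incoming ligand, so I watched c(incoming ligand): the rise can last only while it lasts.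

- the moment within 5.0 h at which there is most complex with three exchanged
- the amount of complex with three exchanged, in percent of the starting complex charged, at that time

My own reckoning put the peak near the top reading, about 0.13 h and 23 %, with the reading's scatter. The forecast gave 0.17 h and 23 %, holding that “the maximum lies in the early phase”.

The flask gave 23.0 % at 0.142 h, when incoming ligand stood at 5.10 % of its own charge.

    starting complex + incoming ligand → leaving ligand + complex with one exchanged (k = 20.0 M⁻¹ min⁻¹)
    complex with one exchanged + incoming ligand → leaving ligand + complex with two exchanged (k = 29.0 M⁻¹ min⁻¹)
    complex with two exchanged + incoming ligand → leaving ligand + complex with three exchanged (k = 55.0 M⁻¹ min⁻¹)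
    complex with three exchanged ⇌ isomer of the product (K = 0.500, k = 0.0100 min⁻¹)
    complex with two exchanged → side product (k = 1.20 min⁻¹)
    2 incoming ligand → homo dimer (k = 0.710 M⁻¹ min⁻¹)

That peak is about a third of the ceiling of 66.7 %. The neighbour flask with 0.060 M of incoming ligand has a ceiling of 40.0 %, and its best was 10.7 %, a share of 0.267.

The readings come from a simulation with constants of no real substance; noise was put on by code.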